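A half-life of 5.64 h for the initiator, far shorter than the 3.0 d of the run, is the number I start from, since the chains in this flask need fresh radicals.

substrate 1.5 M; coupling partner 1.80 equiv; initiator 1 mol%; time 3.0 d

    initiator → 2 initiating radical (k1 = 0.123 h⁻¹)
    substrate + initiating radical → capped initiator + first chain carrier (k2 = 28200 M⁻¹ s⁻¹)
    coupling partner + first chain carrier → target + second chain carrier (k3 = 1.97 × 10⁶ M⁻¹ h⁻¹)
    substrate + second chain carrier → by-product + first chain carrier (k4 = 1.69 × 10⁶ M⁻¹ h⁻¹)
    2 second chain carrier → ended chains (k5 = 5.4 × 10⁸ M⁻¹ s⁻¹)
    2 substrate → homo dimer (k6 = 9.89 × 10⁻⁵ M⁻¹ h⁻¹)
    target ⇌ isomer of the product (K7 = 0.97, k7 = 0.316 h⁻¹)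

- percent here means substrate units held: one homo dimer counts as two
- two of one species on the left: rate k times its square, two consumed each time
- the reaction counts as stopped when no species that holds the substrate changes by six tenths of a point or more over the second half of the time
- run time (flask): 3.0 d

- why nothing more happens at 3.0 d, or that something still does (forward and back rates have come level / it is still moving / the coupling partner has run out first / all of the substrate has reacted)
- how much of the substrate has reacted by 3.0 d
- how much target there is at 3.0 d, in percent of the substrate charged
- how much isomer of the product there is at 3.0 d, in percent of the substrate charged

Radicals enter through the initiator and leave when two second chain carriers meet, so in this flask making and ending balance at a second chain carrier of 3.08 × 10⁻⁸ M at the start. The substrate therefore falls pseudo-first-order at 0.0521 h⁻¹, but that constant follows the square root of the initiator and fades over 16.3 h. This fading time is shorter than the 19.2 h the chain needs at its starting rate for one e-fold of substrate, so I expect the radical supply to give out first, and for 3.0 d I reckon the initiator at 0.0143% of its charge. I call 0.836 the chain reach, the fall in the natural logarithm of the substrate that the chains bring by the end of the run. Taken by itself, it gives 56.7% reacted.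

The weak link is that the reach counts chain turns, whereas each initiator gives two radicals and each radical caps a substrate, which takes 2.00% of the charge. Reforged with that factor, and with the homo dimer left out, the reckoning gives 57.5% reacted. Each turn takes one coupling partner, and more of it was charged than of substrate. Target and isomer of the product relax in 1.08 h, much shorter than the run, so they share the reacted substrate by the equilibrium constant: 29.2% target and 28.3% isomer of the product. Over the second half of the run I reckon the substrate to fall by 3.6 percentage points, so I say the flask has not stopped.

The forecast reads 58.3% reacted, 29.3% target and 28.4% isomer of the product, with the pair “essentially at equilibrium”, and says it is still moving. The simulated flask gives 58.3% reacted, 29.3% target and 28.4% isomer of the product, and it is still moving.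

In the neighbouring flask with 2.5 mol% of initiator and the other charges unchanged, the chain reach grows with the square root of the loading to 1.32, so with 5.00% of the charge taken by capping I reckon 74.7% reacted and 37.9% target. That flask gives 75.7% reacted, 38.3% target and 37.1% isomer of the product, and it ends with 24.3% of the substrate left, less than its target.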